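# Gardenin E by carbonylative union of an aryl iodide and a methyl ketone: synthesis design

## The problem

Gardenin E (15) is an achiral flavone, so there is no stereocenter to set and none that could control another; the whole difficulty lies in the oxygenation pattern. Ring A is a fully substituted benzene: C5 carries a free hydroxyl, C6, C7 and C8 carry methoxy groups, and C4a and C8a are the fusion atoms to the pyranone ring C, whose C2 bears ring B. A synthesis must therefore put five oxygens on one benzene ring and tell the C5 oxygen from the three methylated ones. On ring B it must keep the 3'- and 5'-hydroxyls free beside the 4'-methoxy group. The fragile features are the electron-rich phenols (easily oxidised to quinones), the methyl ethers close to the C4 carbonyl (removed by Lewis acids), and the C2=C3 bond of ring C (reducible and open to nucleophiles). The feature that invites a short route is that C4 is a lone carbonyl carbon between C4a of ring A and C3, which is a methylene in the open-chain form. It can therefore be supplied as carbon monoxide between an aryl halide and a ketone enolate. Equally important, both carbons ortho to C4a (C5 and C8a) carry oxygen and C6 and C8 carry the same methoxy group, so the aryl unit on C4 has a mirror plane through C4a and C7. Whichever ortho oxygen closes ring C, the same flavone results, the other oxygen is left as the 5-hydroxyl, and an acid-induced Wessely–Moser interchange would be degenerate.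

## Retrosynthesis

**Ring C, bond O1–C2.** Target 15 is opened at O1–C2 to the 2,6-dihydroxyaryl 1,3-diketone 14. Cyclodehydration of such diketones is the most dependable flavone closure, and here it cannot give a regioisomer because the two ortho hydroxyls of 14 are equivalent. The closure needs only acid, so the four phenols are best masked by groups that acid also removes. Diketone 13 therefore carries four methoxymethyl ethers, and a single acid treatment should unmask 14 and close ring C. Benzyl ethers were weighed for the same positions. They would need a separate hydrogenolysis in the presence of an enolised diketone, and they are bulkier at the two ring A ortho positions next to the carbon that must bind palladium. The methoxymethyl group is smaller and also serves as a directing group further back.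

**Bonds C4a–C4 and C4–C3.** Diketone 13 is cut on both sides of C4 into aryl iodide 6, carbon monoxide 11 and methyl ketone 10. The neighbouring cut at C2–C3 (Claisen or Baker–Venkataraman logic) would need an acetyl or carboxyl group on the pentaoxygenated ring first, and would then need a condensation at or next to a doubly ortho-substituted carbonyl group. The carbonylative cut makes both bonds to C4 in one operation and uses the crowding to advantage: an aryl–palladium bond flanked by two ether groups inserts CO readily but couples directly with an enolate only slowly. The precursors are far simpler than 13: one symmetric pentaoxygenated iodobenzene and one acetophenone, each with a single reactive site. The forward reaction must give C-aroylation of the enolate in preference to direct arylation, O-aroylation and reduction of the iodide.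

**Aryl iodide 6.** The C–I bond is traced to the only ring C–H of 4, which lies between two methoxymethoxy groups. Directed lithiation to aryllithium 5 and an iodine quench is therefore regiochemically unambiguous. Ether 4 comes from resorcinol 3 by O-alkylation, and the two C–O bonds of 3 are cut back to the C–Br bonds of 2. Dibromide 2 is the expected product of twofold bromination of 1,2,3-trimethoxybenzene (1), because C4 and C6 of 1 are each ortho to one outer methoxy group and para to the other. The three contiguous methoxy groups of the target (C6, C7, C8) are thus bought in 1, and only the two oxygens that must end up different (O1 and the 5-hydroxyl) are introduced.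

**Methyl ketone 10.** The acetyl C–CH3 bond is cut to Weinreb amide 9, made in the flask from ester 8. Ester 8 is the bis(methoxymethyl) ether of commercial methyl 3,5-dihydroxy-4-methoxybenzoate (7), which already holds the complete ring B pattern with the 4'-oxygen methylated.

## Roads not taken

**Alternative 1:** Here ring C is closed last at O1–C8a by C–H functionalisation. The open-chain precursor is 1-[4-methoxy-3,5-bis(pivaloyloxy)phenyl]-3-(2,3,4,5-tetramethoxyphenyl)propane-1,3-dione (A1). Anodic oxidation would generate the arene radical cation, and the enol oxygen would attack its only C–H carbon to give 5,6,7,8,4'-pentamethoxy-3',5'-bis(pivaloyloxy)flavone (A2). Pivalate cleavage and chelation-controlled removal of the 5-methyl ether with BCl3 would then lead to 15.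
- Merits: no halogen, no palladium, no CO, and no phenol protection on ring A; the closure site is fixed by the single C–H. In these respects it is better than the chosen plan.
- Weak points: dehydrogenative C–O closure of a diketone enol onto a tetraalkoxyarene is not an established flavone synthesis. The radical cation of a tetramethoxyarene is as likely to be attacked at a methoxy-bearing carbon (leading to quinone-type products) as at C–H. The enol of A1 and the product A2 are themselves oxidisable. Two further steps follow, one of which must distinguish the 5-methoxy group from the 6-methoxy group.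
- Comparison: the chosen plan needs four steps to build iodide 6. Against that, every one of its steps has direct precedent, and the 5-hydroxyl appears without any demethylation.

**Alternative 2:** Ring A is built onto a preformed pyranone. 2-[3,5-Bis(benzyloxy)-4-methoxyphenyl]-4H-pyran-4-one (A4), metalated at C6, would add to dimethyl squarate (A3) to give racemic 4-{6-[3,5-bis(benzyloxy)-4-methoxyphenyl]-4-oxo-4H-pyran-2-yl}-4-hydroxy-2,3-dimethoxycyclobut-2-en-1-one (A5). On heating, A5 should open to a vinylketene that closes by 6π electrocyclisation onto the neighbouring pyranone C–H, forming C4a–C5 and giving 3',5'-bis(benzyloxy)-5,8-dihydroxy-6,7,4'-trimethoxyflavone (A6). Selective methylation of the unchelated 8-hydroxyl and debenzylation would finish the synthesis.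
- Merits: all ring A oxygens come from A3 in the right places, no pentaoxygenated benzene has to be functionalised, and the 5-hydroxyl is differentiated by its hydrogen bond. This is more elegant than making resorcinol 3 from dibromide 2.
- Weak points: a 4-pyranone metalated next to the ring oxygen is prone to self-addition and ring opening. A4 needs its own multistep preparation. Hydroquinone A6 is very easily oxidised to the 5,8-quinone. Two selective steps remain after the key step.
- Comparison: the route would be clearly longer than the eight steps planned here, and its key intermediate is less stable than any compound of the chosen route.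

**Alternative 3:** Ring B is made de novo. The carbanion from the 2-methyl group of 5,6,7,8-tetramethoxy-2-methyl-4H-chromen-4-one (A7) would add to C2 of 3,5-bis(benzyloxy)-4H-pyran-4-one (A8). Ring opening and aldol reclosure would form C1'–C2' and C1'–C6' and deliver 3',5'-bis(benzyloxy)-4'-hydroxy-5,6,7,8-tetramethoxyflavone (A9).
- Merits: the 4'-oxygen emerges as the only free phenol, ready for methylation; the step is convergent and free of transition metals.
- Weak points: the step rebuilds a ring B pattern that is commercial in 7. A7 still requires a classical chromone synthesis on a tetraoxygenated phenol, and A8 is not a stock compound. 4-Pyranones are modest electrophiles at C2, and the anion of A7 can add to a second molecule of A7 at its own C2. After A9 come methylation, debenzylation and selective 5-demethylation.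
- Comparison: the chosen plan is shorter and avoids the late selective demethylation. Alternative 3 avoids handling CO, which is its only real advantage.

Key step: step 7

## Route

Remark on the chemistry: 13 and 14 are drawn as diketones; both should exist largely as chelated enols (14 partly as its cyclic hemiketal), which does not affect the route. Compounds 1, 7 and 11 are taken to be commercial.

Step 1
Reactants: 1 1,2,3-trimethoxybenzene
Product: 2 1,5-dibromo-2,3,4-trimethoxybenzene
Conditions: NBS (2.1 equiv), MeCN, 0 °C to rt
Reagents that add atoms: N-bromosuccinimide, O=C1CCC(=O)N1Br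
Why: Electrophilic aromatic bromination; C4 and C6 of 1 are each ortho to one outer methoxy group and para to the other, whereas C5 is activated only by the central methoxy group, which is twisted out of conjugation, so both bromines should enter at C4 and C6.

Step 2
Reactants: 2 1,5-dibromo-2,3,4-trimethoxybenzene
Product: 3 4,5,6-trimethoxybenzene-1,3-diol
Conditions: Pd2(dba)3 (2 mol%), tBuXPhos (8 mol%), KOH (6 equiv), 1,4-dioxane/H2O (1:1), 100 °C, argon; then aq. HCl
Reagents that add atoms: potassium hydroxide, [K+].[OH-]
Why: Palladium-catalysed hydroxylation of aryl bromides (C–O cross-coupling with hydroxide); the bulky biaryl phosphine favours C–O reductive elimination to the phenoxide over diaryl ether formation, and the first phenoxide sits meta to the second bromide, so it hardly slows the second oxidative addition.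

Step 3
Reactants: 3 4,5,6-trimethoxybenzene-1,3-diol
Product: 4 1,2,3-trimethoxy-4,6-bis(methoxymethoxy)benzene
Conditions: MOMCl (3 equiv), iPr2NEt (4 equiv), CH2Cl2, 0 °C to rt
Reagents that add atoms: chloromethyl methyl ether, COCCl
Why: O-Alkylation of both phenols by the reactive alpha-chloro ether (Williamson-type acetal formation); the air-sensitive diol is capped at once and the methyl ethers are untouched.

Step 4
Reactants: 4 1,2,3-trimethoxy-4,6-bis(methoxymethoxy)benzene
Product: 6 2-iodo-4,5,6-trimethoxy-1,3-bis(methoxymethoxy)benzene, via aryllithium 5 (not isolated)
Conditions: n-BuLi (1.2 equiv), THF, 0 °C; then I2 (1.3 equiv), −78 °C to rt; aq. Na2S2O3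
Reagents that add atoms: iodine, II
Why: Directed ortho-metalation; the only ring hydrogen of 4 lies between two methoxymethoxy groups that cooperate in guiding n-BuLi, and iodinolysis of aryllithium 5 places iodine at the future C4a with no regiochemical alternative.

Step 5
Reactants: 7 methyl 3,5-dihydroxy-4-methoxybenzoate
Product: 8 methyl 4-methoxy-3,5-bis(methoxymethoxy)benzoate
Conditions: MOMCl (3 equiv), iPr2NEt (4 equiv), CH2Cl2, 0 °C to rt
Reagents that add atoms: chloromethyl methyl ether, COCCl
Why: Same acetal-forming O-alkylation as in step 3; the ester and the 4-methoxy group are inert.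

Step 6
Reactants: 8 methyl 4-methoxy-3,5-bis(methoxymethoxy)benzoate
Product: 10 1-[4-methoxy-3,5-bis(methoxymethoxy)phenyl]ethan-1-one, via Weinreb amide 9 (not isolated)
Conditions: MeNHOMe·HCl (1.55 equiv), iPrMgCl (3.0 equiv), THF, −20 °C; then MeMgBr (2.0 equiv), 0 °C; aq. NH4Cl
Reagents that add atoms: methylmagnesium bromide, C[Mg]Br; N,O-dimethylhydroxylamine hydrochloride, CNOC.Cl (its atoms stay only in intermediate 9)
Why: One-flask Weinreb ketone synthesis; the magnesium amide of N,O-dimethylhydroxylamine converts the ester into amide 9, and the chelated tetrahedral adduct of 9 with MeMgBr survives until work-up, so the addition should stop at the methyl ketone.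

Step 7
Reactants: 6 2-iodo-4,5,6-trimethoxy-1,3-bis(methoxymethoxy)benzene; 10 1-[4-methoxy-3,5-bis(methoxymethoxy)phenyl]ethan-1-one; 11 carbon monoxide
Product: 13 1-[3,4,5-trimethoxy-2,6-bis(methoxymethoxy)phenyl]-3-[4-methoxy-3,5-bis(methoxymethoxy)phenyl]propane-1,3-dione, via sodium enolate 12 (not isolated)
Conditions: 10 (2.0 equiv), NaN(SiMe3)2 (2.0 equiv), THF, 0 °C; then 6 (1.0 equiv), Pd(dba)2 (5 mol%), Xantphos (5 mol%), CO (1 atm), THF, 60 °C; aq. NH4Cl
Reagents that add atoms: none
Why: This is the palladium-catalysed three-component carbonylative alpha-arylation of a ketone, a known way from aryl iodides, CO and ketone enolates to 1,3-diketones. Zerovalent palladium inserts into the C–I bond of 6; the resulting aryl-palladium iodide (divalent palladium) is flanked by two ortho ether groups, so migratory insertion of CO, which relieves that crowding, should be fast and forms the C4a–C4 bond in an aroyl-palladium species. Sodium enolate 12 replaces iodide at palladium, and C–C reductive elimination from the C-bound aroyl(enolate) complex forms C4–C3 and returns zerovalent palladium. The diketone is deprotonated at once by the second equivalent of 12, which removes it from further aroylation as a chelated sodium diketonate; the ketone 10 released in this way is recovered. No ring is closed and no stereocenter is formed. The selectivity required is carbonylative coupling at carbon in preference to direct alpha-arylation, O-aroylation and hydrodeiodination: the two ortho substituents retard C–C reductive elimination from an aryl(enolate) complex far more than they retard CO insertion, the wide-bite-angle bisphosphine Xantphos speeds reductive elimination from the acyl complex, and the CO atmosphere keeps the aroyl form populated. Using the preformed enolate as the only base leaves no free amide base to intercept the aroyl-palladium species, and the methoxymethyl and methyl ethers are inert to the base and the catalyst.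

Step 8
Reactants: 13 1-[3,4,5-trimethoxy-2,6-bis(methoxymethoxy)phenyl]-3-[4-methoxy-3,5-bis(methoxymethoxy)phenyl]propane-1,3-dione
Product: 15 Gardenin E (5-hydroxy-2-(3,5-dihydroxy-4-methoxyphenyl)-6,7,8-trimethoxy-4H-chromen-4-one), via tetraphenol diketone 14 (not isolated)
Conditions: conc. HCl, MeOH, 65 °C
Reagents that add atoms: none
Why: Acid-catalysed transacetalisation of the four methoxymethyl ethers to methanol frees 14, whose ortho hydroxyl adds to the C2 carbonyl (6-exo-trig hemiketal formation) and loses water, the classical cyclodehydration of 2-hydroxyaryl 1,3-diketones to flavones; the two ortho hydroxyls are equivalent, so only one flavone can form and the other oxygen remains as the chelated 5-hydroxyl.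

## Compound list

1 | 1,2,3-trimethoxybenzene | COc1cccc(OC)c1OC | starting material
2 | 1,5-dibromo-2,3,4-trimethoxybenzene | COc1c(Br)cc(Br)c(OC)c1OC | intermediate
3 | 4,5,6-trimethoxybenzene-1,3-diol | COc1c(O)cc(O)c(OC)c1OC | intermediate
4 | 1,2,3-trimethoxy-4,6-bis(methoxymethoxy)benzene | COCOc1cc(OCOC)c(OC)c(OC)c1OC | intermediate
5 | [3,4,5-trimethoxy-2,6-bis(methoxymethoxy)phenyl]lithium | [Li]c1c(OCOC)c(OC)c(OC)c(OC)c1OCOC | intermediate (not isolated)
6 | 2-iodo-4,5,6-trimethoxy-1,3-bis(methoxymethoxy)benzene | COCOc1c(I)c(OCOC)c(OC)c(OC)c1OC | intermediate
7 | methyl 3,5-dihydroxy-4-methoxybenzoate | COC(=O)c1cc(O)c(OC)c(O)c1 | starting material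
8 | methyl 4-methoxy-3,5-bis(methoxymethoxy)benzoate | COCOc1cc(C(=O)OC)cc(OCOC)c1OC | intermediate
9 | N,4-dimethoxy-3,5-bis(methoxymethoxy)-N-methylbenzamide | COCOc1cc(C(=O)N(C)OC)cc(OCOC)c1OC | intermediate (not isolated)
10 | 1-[4-methoxy-3,5-bis(methoxymethoxy)phenyl]ethan-1-one | COCOc1cc(C(C)=O)cc(OCOC)c1OC | intermediate
11 | carbon monoxide | [C-]#[O+] | starting material
12 | sodium 1-[4-methoxy-3,5-bis(methoxymethoxy)phenyl]ethen-1-olate | [Na+].[O-]C(=C)c1cc(OCOC)c(OC)c(OCOC)c1 | intermediate (not isolated)
13 | 1-[3,4,5-trimethoxy-2,6-bis(methoxymethoxy)phenyl]-3-[4-methoxy-3,5-bis(methoxymethoxy)phenyl]propane-1,3-dione | COCOc1cc(C(=O)CC(=O)c2c(OCOC)c(OC)c(OC)c(OC)c2OCOC)cc(OCOC)c1OC | intermediate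
14 | 1-(2,6-dihydroxy-3,4,5-trimethoxyphenyl)-3-(3,5-dihydroxy-4-methoxyphenyl)propane-1,3-dione | COc1c(O)cc(C(=O)CC(=O)c2c(O)c(OC)c(OC)c(OC)c2O)cc1O | intermediate (not isolated)
15 | Gardenin E, 5-hydroxy-2-(3,5-dihydroxy-4-methoxyphenyl)-6,7,8-trimethoxy-4H-chromen-4-one (achiral) | COc1c(O)cc(-c2cc(=O)c3c(O)c(OC)c(OC)c(OC)c3o2)cc1O | target

## Step count and risks

Total step count: 8 (steps 1–4 for ring A, steps 5–6 for ring B, steps 7–8 for union and closure).
Longest linear sequence: 6 steps (1 → 2 → 3 → 4 → 6 → 13 → 15; steps 1, 2, 3, 4, 7, 8).

**Step 7 (key step).** The most likely failure is slow acyl transfer at the doubly ortho-substituted aroyl-palladium centre. The aryl-palladium species could then be lost to hydrodeiodination, to direct enolate arylation, or to O-aroylation of the enolate. Fallback, setting out from 4 and 8: aryllithium 5, generated from 4 as in step 4, is acylated with N-methoxy-N-methylacetamide to give 1-[3,4,5-trimethoxy-2,6-bis(methoxymethoxy)phenyl]ethan-1-one F1. F1 is deprotonated at its unhindered methyl group with LiN(SiMe3)2 in THF and condensed with ester 8 in a crossed Claisen reaction. This forms C2–C3 instead of the bonds to C4 and comes back to the route at 13.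

**Step 2.** Twofold hydroxylation may stall after the first C–O coupling or drift into diaryl ether formation between a phenoxide and remaining bromide. The electron-rich dianion is also sensitive to adventitious oxygen at 100 °C. Fallback, setting out from 2: Miyaura borylation (B2pin2, Pd(dppf)Cl2, KOAc, 1,4-dioxane, 90 °C) gives 2,2'-(4,5,6-trimethoxy-1,3-phenylene)bis(4,4,5,5-tetramethyl-1,3,2-dioxaborolane) F2. Oxidation with H2O2/NaOH at 0 °C then returns to the route at 3.

**Step 4.** Lithiation could remain incomplete, or the aryllithium could be protonated during the quench, returning 4, which is hard to separate from 6. Fallback, setting out from 3: electrophilic iodination of the free resorcinol at its only ring C–H (I2, NaHCO3, THF/H2O, 0 °C) gives 2-iodo-4,5,6-trimethoxybenzene-1,3-diol F3. Capping with MOMCl/iPr2NEt as in step 3 comes back to the route at 6.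

**Step 6.** If amide formation is incomplete when MeMgBr is added, the Grignard reagent will add twice to remaining ester and give the tertiary carbinol. Fallback, setting out from 8: saponification (LiOH, THF/H2O) gives 4-methoxy-3,5-bis(methoxymethoxy)benzoic acid F4. F4 is treated with MeLi (2.2 equiv, THF, 0 °C) and quenched with water, which returns to the route at 10.

**Step 8.** The formaldehyde equivalents released in hot acid may alkylate the active methylene of the diketone or the electron-rich phenol rings. Dehydration of the hemiketal may also stop short. Fallback, setting out from 13: the ethers are cleaved under non-protic conditions with ZnBr2 and n-PrSH in CH2Cl2 at 0 °C, which traps the methoxymethyl cation as a thioacetal, and 14 is isolated. 14 is then cyclodehydrated separately with catalytic H2SO4 in AcOH at 80 °C, coming back to the route at 15. This fallback makes no compound outside the list.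

## Further compounds

F1 | step 7 | 1-[3,4,5-trimethoxy-2,6-bis(methoxymethoxy)phenyl]ethan-1-one | CC(=O)c1c(OCOC)c(OC)c(OC)c(OC)c1OCOC
F2 | step 2 | 2,2'-(4,5,6-trimethoxy-1,3-phenylene)bis(4,4,5,5-tetramethyl-1,3,2-dioxaborolane) | COc1c(B2OC(C)(C)C(C)(C)O2)cc(B2OC(C)(C)C(C)(C)O2)c(OC)c1OC
F3 | step 4 | 2-iodo-4,5,6-trimethoxybenzene-1,3-diol | COc1c(O)c(I)c(O)c(OC)c1OC
F4 | step 6 | 4-methoxy-3,5-bis(methoxymethoxy)benzoic acid | COCOc1cc(C(=O)O)cc(OCOC)c1OC
F0 | step 8 | none | none
A1 | alternative 1 | 1-[4-methoxy-3,5-bis(pivaloyloxy)phenyl]-3-(2,3,4,5-tetramethoxyphenyl)propane-1,3-dione | COc1cc(C(=O)CC(=O)c2cc(OC(=O)C(C)(C)C)c(OC)c(OC(=O)C(C)(C)C)c2)c(OC)c(OC)c1OC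
A2 | alternative 1 | 5,6,7,8,4'-pentamethoxy-3',5'-bis(pivaloyloxy)flavone | COc1c(OC(=O)C(C)(C)C)cc(-c2cc(=O)c3c(OC)c(OC)c(OC)c(OC)c3o2)cc1OC(=O)C(C)(C)C
A3 | alternative 2 | dimethyl squarate (3,4-dimethoxycyclobut-3-ene-1,2-dione) | COC1=C(OC)C(=O)C1=O
A4 | alternative 2 | 2-[3,5-bis(benzyloxy)-4-methoxyphenyl]-4H-pyran-4-one | O=c1ccoc(-c2cc(OCc3ccccc3)c(OC)c(OCc3ccccc3)c2)c1
A5 | alternative 2 | 4-{6-[3,5-bis(benzyloxy)-4-methoxyphenyl]-4-oxo-4H-pyran-2-yl}-4-hydroxy-2,3-dimethoxycyclobut-2-en-1-one (racemic) | COC1=C(OC)C(O)(c2cc(=O)cc(-c3cc(OCc4ccccc4)c(OC)c(OCc4ccccc4)c3)o2)C1=O
A6 | alternative 2 | 3',5'-bis(benzyloxy)-5,8-dihydroxy-6,7,4'-trimethoxyflavone | COc1c(OCc2ccccc2)cc(-c2cc(=O)c3c(O)c(OC)c(OC)c(O)c3o2)cc1OCc1ccccc1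
A7 | alternative 3 | 5,6,7,8-tetramethoxy-2-methyl-4H-chromen-4-one | Cc1cc(=O)c2c(OC)c(OC)c(OC)c(OC)c2o1
A8 | alternative 3 | 3,5-bis(benzyloxy)-4H-pyran-4-one | O=c1c(OCc2ccccc2)cocc1OCc1ccccc1
A9 | alternative 3 | 3',5'-bis(benzyloxy)-4'-hydroxy-5,6,7,8-tetramethoxyflavone | COc1c(OC)c(OC)c2oc(-c3cc(OCc4ccccc4)c(O)c(OCc4ccccc4)c3)cc(=O)c2c1OC
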